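The earlier runs and the new flask are calculated for an exercise.

- The choice here is to rank these flasks by where each one stops, and to reckon each stop from one number read off the two earlier runs.

| flask | substrate | coupling partner | free catalyst | impurity | remark | time |
|---|---|---|---|---|---|---|
| violet | 20 mM | 36 mM | 60 µM | 41 µM | run made earlier |  |
| grey | 20 mM | 36 mM | 80 µM | 41 µM | run made earlier |  |
| spring | 60 mM | 36.0 mM | 40 µM | 30 µM |  | 15 d |
| summer | 20 mM | 80.0 mM | 40 µM | 80 µM |  | 15 d |
| dawn | 5.0 mM | 36.0 mM | 40 µM | 120 µM |  | 15 d |
| winter | 20 mM | 36.0 mM | 40 µM | 41 µM |  | 15 d |

| violet: time / d | violet: target / % | grey: time / d | grey: target / % |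
|---|---|---|---|
| 0.208 | 10.3 | 0.250 | 15.8 |
| 0.625 | 24.3 | 0.417 | 24.8 |
| 1.04 | 34.1 | 0.625 | 33.6 |
| 1.67 | 45.9 | 1.04 | 48.4 |
| 2.50 | 58.6 | 1.67 | 66.5 |
| 3.00 | 65.4 | 3.00 | 90.4 |

(scatter of a reading: 0.3 percentage points)

* ranking by amount of target, in percent of the substrate charged, from high to low, at 15 d (spring / summer / dawn / winter)
* the same order at 3.0 d (spring / summer / dawn / winter)
* the amount of target, in percent of the substrate charged of the flask you put first, at 15 d
* the amount of target, in percent of the substrate charged of the flask you put last, at 15 d

- candidate steps: substrate + free catalyst -> catalyst intermediate A; coupling partner + catalyst intermediate A -> catalyst intermediate B; catalyst intermediate B -> free catalyst + target; free catalyst + impurity -> spent catalyst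
- no earlier run changes the charge of impurity; that part of a forecast is a guess

- Free catalyst enters two competing steps, one with substrate and one with impurity, so its concentration cancels from the ratio of their relative rates. Hence ln(charged impurity/impurity left) = σ × ln(charged substrate/substrate left) for a flask running by the candidate steps, with σ a constant of the pair.
- The violet and grey runs share their charges of substrate and coupling partner and differ in catalyst charge, so at equal conversion they hold equal substrate and coupling partner. Their rate ratio r then equals (grey charge − L)/(violet charge − L), where L is the catalyst lost to impurity by that conversion.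
- The first way uses the first two readings of each run: r = 1.61, so L = 27.0 µM around a mean conversion of 18.8%, which reads as σ = 5.14.
- The second way uses the next two readings of each run, which share none with the first: r = 1.90, L = 37.9 µM, mean conversion 40.5%, so σ = 4.96.
- The two ways share no reading and differ by 0.185, and each σ remains a reading that carries the scatter of 0.3 percentage points. Their mean, 5.05, is carried on as the selectivity factor: the log units of impurity lost per log unit of substrate lost.
- Summer holds more impurity than catalyst, so its catalyst should end spent with 40.0 µM of impurity left, and σ turns that into 12.8% of target.
- Dawn holds more impurity than catalyst, and the same reckoning gives 7.71%.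
- Winter holds more impurity than catalyst, by 1.00 µM, so its catalyst should end spent with that much impurity left, and its stop lies at 52.1%, if slowly reached.
- Spring holds more catalyst than impurity, so catalyst survives there, and coupling partner, the limiting reagent at 36.0 mM against 60 mM of substrate, caps target at 60.0%, above the winter stop.
- This reckoning therefore ranks spring, winter, summer, dawn, but it counts stops rather than time and gives no order at 3.0 d.
- The forecast says spring > winter > summer > dawn at 15 d and winter > spring > summer > dawn at 3.0 d, with 55% (50% to 59%) for spring and 7.1% (5.8% to 8.6%) for dawn at 15 d, on the ground: “Poisoning is therefore slow and hits only free catalyst”.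
- The flasks give spring > winter > summer > dawn at 15 d and winter > spring > summer > dawn at 3.0 d, with spring at 58.2%, winter 47.3%, summer 12.5% and dawn 7.52% at 15 d.

    substrate + free catalyst → catalyst intermediate A (k = 1600 M⁻¹ h⁻¹)
    coupling partner + catalyst intermediate A → catalyst intermediate B (k = 1700 M⁻¹ h⁻¹)
    catalyst intermediate B → free catalyst + target (k = 15.0 h⁻¹)
    free catalyst + impurity → spent catalyst (k = 8300 M⁻¹ h⁻¹)

- Dawn gives 7.52% against the reckoned 7.71%, with spent catalyst at 100% of the catalyst charged. Spring keeps 42% of its substrate at 15.0 d, which σ turns into 1.21% of its impurity charge, and the flask holds 1.1%. The neighbour flask, spring with 150 mM of substrate, has its cap at 24.0% and gives 24.0% of target, with coupling partner down to 0.0286%. Its 76.0% of substrate left turns through σ into 25.0% of its impurity charge, and that flask holds 24.1%.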